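**Retrosynthetic overview**

1. Numbering: ring A = C1–C5 and C10 (OH on C3, CMe2 = C4, ring methyl = C25 on C10), side chain C6–C9 and C11–C22 from C5. Camelliol C 29 is cut at C9–C11 (B-alkyl Suzuki–Miyaura) into vinyl iodide 24 and a homofarnesyl borane made from farnesol; C8=C9 comes from methylalumination of alkyne 22, C6–C7 from alkylation of sulfone 17.
2. Ring A is closed at C3–C4 (14 to 16) by a strain-release radical cascade: a primary radical at C25 opens the C10–C4 bond of a 2,2-dimethylcyclopropane, and the tertiary C4 radical adds 6-exo to the C3 aldehyde. The exocyclic C10=C25 bond is then moved into the ring (C10=C1).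
3. Enabling feature: in ring A the quaternary C4 is homoallylic to the methyl carbon on C10 (C4–C5–C10–C25), so ring A is the ring-opened form of a C4/C5/C10 cyclopropylcarbinyl system, and the carbinol carbon C3 lies five atoms from C4 along C10–C1–C2.
4. Cyclopropane 14 comes from bicyclic lactone 5 (enantioselective intramolecular cyclopropanation of prenyl diazoacetate, sets C5), alpha-alkylation (C1–C3 arm) and thiolate opening (C6 handle).
5. Ring order: cyclopropane inside a temporary lactone (step 3), lactone opened (step 5), then ring A as the cyclopropane is consumed (step 10).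

Key step: step 10

**Route**

Step 1
Reactants: 1 3-methylbut-2-en-1-ol (prenol); 2 bromoacetyl bromide
Product: 3 3-methylbut-2-en-1-yl bromoacetate
Conditions: NaHCO3, MeCN, 0 °C
Reagents that add atoms: none
Why: O-acylation of the primary allylic alcohol by the acid bromide, with bicarbonate taking up HBr so that the acid-sensitive prenyl ester survives; no stereocentre.

Step 2
Reactants: 3 3-methylbut-2-en-1-yl bromoacetate
Product: 4 3-methylbut-2-en-1-yl diazoacetate
Conditions: TsNHNHTs, DBU, THF, 0 °C
Reagents that add atoms: N,N'-ditosylhydrazine, Cc1ccc(cc1)S(=O)(=O)NNS(=O)(=O)c1ccc(C)cc1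
Why: N-alkylation of the bis-sulfonylhydrazine by the bromoacetate followed by twofold base-induced loss of sulfinate is a standard diazoacetate synthesis.

Step 3
Reactants: 4 3-methylbut-2-en-1-yl diazoacetate
Product: 5 (1S,5R)-6,6-dimethyl-3-oxabicyclo[3.1.0]hexan-2-one
Conditions: Rh2(5S-MEPY)4 (1 mol%), CH2Cl2, reflux, slow addition of 4
Reagents that add atoms: none
Why: Intramolecular carbene cyclopropanation of the allylic diazoacetate by the chiral dirhodium carboxamidate should give the cis-fused lactone, the ligand shell choosing the alkene face and so both cyclopropane stereocentres (the CH carbon next to CH2O becomes C5 of the target).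

Step 4
Reactants: 5 (1S,5R)-6,6-dimethyl-3-oxabicyclo[3.1.0]hexan-2-one; 6 3-bromo-1,1-dimethoxypropane
Product: 8 (1S,5S)-1-(3,3-dimethoxypropyl)-6,6-dimethyl-3-oxabicyclo[3.1.0]hexan-2-one, via lithiated lactone 7 (not isolated)
Conditions: LiN(i-Pr)2, THF, −78 °C; then 6, DMPU, −78 °C to 0 °C
Reagents that add atoms: none
Why: Lithiation–alkylation of a cyclopropanecarboxylate at its alpha-carbon; the cis ring fusion fixes the bridgehead anion, so the C1–C3 arm enters with retention and the quaternary centre (later C10, which ends sp2) needs no control.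

Step 5
Reactants: 8 (1S,5S)-1-(3,3-dimethoxypropyl)-6,6-dimethyl-3-oxabicyclo[3.1.0]hexan-2-one
Product: 10 (1S,3S)-1-(3,3-dimethoxypropyl)-2,2-dimethyl-3-[(phenylsulfanyl)methyl]cyclopropane-1-carboxylic acid, via sodium carboxylate 9 (not isolated)
Conditions: PhSNa, DMF, 100 °C; then aq. HCl to pH 3
Reagents that add atoms: sodium thiophenolate, [Na+].[S-]c1ccccc1
Why: SN2 opening of the gamma-lactone at its O-alkyl carbon (a cyclopropylcarbinyl CH2) by the soft thiolate tells the two oxygenated carbons apart without protecting groups: C6 receives the sulfur handle and C25 is freed as the acid.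

Step 6
Reactants: 10 (1S,3S)-1-(3,3-dimethoxypropyl)-2,2-dimethyl-3-[(phenylsulfanyl)methyl]cyclopropane-1-carboxylic acid
Product: 11 (1S,3S)-1-(3,3-dimethoxypropyl)-2,2-dimethyl-3-[(phenylsulfonyl)methyl]cyclopropane-1-carboxylic acid
Conditions: 30% aq. H2O2, Na2WO4·2H2O (5 mol%), MeOH, 0 °C to rt
Reagents that add atoms: hydrogen peroxide, OO
Why: Tungstate-catalysed sulfide-to-sulfone oxidation; nothing else is oxidisable, and the sulfone, unlike the sulfide, cannot later release a thiol that would quench the radical chain.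

Step 7
Reactants: 11 (1S,3S)-1-(3,3-dimethoxypropyl)-2,2-dimethyl-3-[(phenylsulfonyl)methyl]cyclopropane-1-carboxylic acid
Product: 12 [(1S,3S)-1-(3,3-dimethoxypropyl)-2,2-dimethyl-3-[(phenylsulfonyl)methyl]cyclopropyl]methanol
Conditions: BH3·SMe2, THF, 0 °C to rt; then MeOH, H2O
Reagents that add atoms: none
Why: Chemoselective borane reduction of the carboxylic acid via the acyloxyborane, which leaves sulfone and acetal untouched.

Step 8
Reactants: 12 [(1S,3S)-1-(3,3-dimethoxypropyl)-2,2-dimethyl-3-[(phenylsulfonyl)methyl]cyclopropyl]methanol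
Product: 13 O-{[(1S,3S)-1-(3,3-dimethoxypropyl)-2,2-dimethyl-3-[(phenylsulfonyl)methyl]cyclopropyl]methyl} O-phenyl carbonothioate
Conditions: PhOC(S)Cl, pyridine, DMAP (cat.), CH2Cl2, rt
Reagents that add atoms: O-phenyl chlorothionoformate, S=C(Cl)Oc1ccccc1
Why: O-thioacylation gives a Barton–McCombie radical precursor under non-ionising conditions, which matters because a true leaving group on this cyclopropylcarbinyl carbon would open the ring by the cationic path.

Step 9
Reactants: 13 O-{[(1S,3S)-1-(3,3-dimethoxypropyl)-2,2-dimethyl-3-[(phenylsulfonyl)methyl]cyclopropyl]methyl} O-phenyl carbonothioate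
Product: 14 O-{[(1S,3S)-2,2-dimethyl-1-(3-oxopropyl)-3-[(phenylsulfonyl)methyl]cyclopropyl]methyl} O-phenyl carbonothioate
Conditions: PPTS (cat.), acetone/H2O, 40 °C
Reagents that add atoms: water, O
Why: Mild acid-catalysed hydrolysis of the dimethyl acetal frees the aldehyde, the thionocarbonate and the alkylcyclopropane being stable to PPTS.

Step 10
Reactants: 14 O-{[(1S,3S)-2,2-dimethyl-1-(3-oxopropyl)-3-[(phenylsulfonyl)methyl]cyclopropyl]methyl} O-phenyl carbonothioate
Product: 16 (1S,3R)-2,2-dimethyl-4-methylidene-3-[(phenylsulfonyl)methyl]cyclohexan-1-ol, via diethylborinate 15 (not isolated)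
Conditions: Bu3SnH (1.3 equiv, syringe pump), AIBN (cat.), Et3B (3 equiv), PhMe, 100 °C, sealed vessel, high dilution; then H2O
Reagents that add atoms: none
Why: Proposed new method: the tributyltin radical adds to the thiocarbonyl sulfur of 14 and the adduct fragments (Barton–McCombie mode) to the primary cyclopropylcarbinyl radical at C25, whose 2,2-dimethylcyclopropane opens at C10–C4 with release of ring strain to give the exocyclic C10=C25 alkene and the tertiary homoallylic radical at C4; this nucleophilic radical adds to the aldehyde carbon C3, and the alkoxyl radical is captured by Et3B (homolytic substitution at boron), which makes the otherwise reversible carbonyl addition productive and carries the chain on through ethyl radical and Bu3SnH. The closest known reaction types are the ring opening of cyclopropylcarbinyl radicals generated in thiocarbonyl deoxygenations and the Et3B-assisted radical cyclization of halo aldehydes to cycloalkanols; their union in one chain with a tertiary radical is not established. The six-membered ring (C3, C4, C5, C10, C1, C2) closes in the 6-exo-trig mode on the C=O bond. C5 is carried unchanged from the cyclopropane, and the new stereocentre C3 should be set by a chair transition state in which the C5 arm and the carbonyl oxygen are both equatorial, placing OH cis to the arm (3S). The step needs cleavage of C10–C4 rather than C10–C5 and cyclization rather than hydrogen transfer: the first is secured by the gem-dimethyl group (tertiary against secondary radical), the second by high dilution, slow addition of Bu3SnH and excess Et3B.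

Step 11
Reactants: 16 (1S,3R)-2,2-dimethyl-4-methylidene-3-[(phenylsulfonyl)methyl]cyclohexan-1-ol
Product: 17 (1S,5R)-4,6,6-trimethyl-5-[(phenylsulfonyl)methyl]cyclohex-3-en-1-ol
Conditions: (salen)CoCl (3 mol%; salen = (R,R)-N,N'-bis(3,5-di-tert-butylsalicylidene)-1,2-cyclohexanediaminate), PhSiH3 (6 mol%), PhH, rt
Reagents that add atoms: none
Why: Cobalt-hydride hydrogen-atom-transfer isomerization of a 1,1-disubstituted alkene: reversible H-atom addition gives the tertiary C10 radical and H-atom return from the accessible C1 methylene (the flanked C5–H is shielded) should place the trisubstituted double bond at C10=C1 without touching a stereocentre.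

Step 12
Reactants: 17 (1S,5R)-4,6,6-trimethyl-5-[(phenylsulfonyl)methyl]cyclohex-3-en-1-ol; 18 3-bromo-1-(trimethylsilyl)prop-1-yne
Product: 20 (1S,5R)-4,6,6-trimethyl-5-[1-(phenylsulfonyl)-4-(trimethylsilyl)but-3-yn-1-yl]cyclohex-3-en-1-ol (epimers at the sulfone carbon), via dilithio sulfone 19 (not isolated)
Conditions: n-BuLi (2.1 equiv), THF, −78 °C; then 18, −78 °C to −30 °C; H2O
Reagents that add atoms: none
Why: Alkylation of the alpha-sulfonyl carbanion by a propargylic bromide (Julia-type C–C bond formation) builds C6–C7; the hindered lithium alkoxide is a spectator at low temperature and the new sulfone-bearing centre is erased in the next step.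

Step 13
Reactants: 20 (1S,5R)-4,6,6-trimethyl-5-[1-(phenylsulfonyl)-4-(trimethylsilyl)but-3-yn-1-yl]cyclohex-3-en-1-ol
Product: 22 (1S,5R)-5-(but-3-yn-1-yl)-4,6,6-trimethylcyclohex-3-en-1-ol, via silylalkyne 21 (not isolated)
Conditions: 6% Na(Hg), MeOH/THF, −20 °C to rt
Reagents that add atoms: none
Why: Reductive desulfonylation by sodium amalgam cleaves the C–S bond of the non-allylic sulfone, and the methoxide formed in the flask then removes the alkynyl silyl group on warming.

Step 14
Reactants: 22 (1S,5R)-5-(but-3-yn-1-yl)-4,6,6-trimethylcyclohex-3-en-1-ol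
Product: 24 (1S,5R)-5-[(3E)-4-iodo-3-methylbut-3-en-1-yl]-4,6,6-trimethylcyclohex-3-en-1-ol, via alkenylalane 23 (not isolated)
Conditions: AlMe3 (3 equiv), Cp2ZrCl2 (25 mol%), H2O (1 equiv), CH2Cl2, −20 °C to rt; then I2, THF, −30 °C
Reagents that add atoms: trimethylaluminium, C[Al](C)C; iodine, II
Why: Negishi carboalumination: zirconium-catalysed syn addition of Me–Al across the terminal alkyne puts methyl on the internal carbon, and iodinolysis with retention gives the E vinyl iodide, which fixes the C8=C9 geometry.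

Step 15
Reactants: 25 (2E,6E)-farnesol
Product: 26 (2E,6E)-farnesal
Conditions: TEMPO (10 mol%), PhI(OAc)2, CH2Cl2, rt
Reagents that add atoms: none
Why: Oxoammonium-mediated oxidation of the allylic alcohol to the enal under neutral conditions should leave the 2E geometry intact.

Step 16
Reactants: 26 (2E,6E)-farnesal
Product: 27 (3E,7E)-4,8,12-trimethyltrideca-1,3,7,11-tetraene
Conditions: Ph3PCH3Br, KOt-Bu, THF, 0 °C to rt
Reagents that add atoms: methyltriphenylphosphonium bromide, C[P+](c1ccccc1)(c1ccccc1)c1ccccc1.[Br-]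
Why: Wittig methylenation of the enal gives the terminal 1,3-diene and supplies C11.

Step 17
Reactants: 24 (1S,5R)-5-[(3E)-4-iodo-3-methylbut-3-en-1-yl]-4,6,6-trimethylcyclohex-3-en-1-ol; 27 (3E,7E)-4,8,12-trimethyltrideca-1,3,7,11-tetraene
Product: 29 camelliol C, via alkylborane 28 (not isolated)
Conditions: 27, 9-BBN, THF, 0 °C to rt; then 24, Pd(dppf)Cl2 (5 mol%), AsPh3, Cs2CO3, DMF/H2O, rt
Reagents that add atoms: none
Why: B-alkyl Suzuki–Miyaura coupling: 9-BBN should add only to the monosubstituted terminal alkene of the diene, and the primary alkylborane couples with the vinyl iodide with retention of the E geometry in the presence of the free hydroxyl.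

**Compound list**

1 | 3-methylbut-2-en-1-ol (prenol) | CC(C)=CCO | starting material
2 | bromoacetyl bromide | BrCC(Br)=O | starting material
3 | 3-methylbut-2-en-1-yl bromoacetate | CC(C)=CCOC(=O)CBr | intermediate
4 | 3-methylbut-2-en-1-yl diazoacetate | CC(C)=CCOC(=O)C=[N+]=[N-] | intermediate
5 | (1S,5R)-6,6-dimethyl-3-oxabicyclo[3.1.0]hexan-2-one | O=C1OC[C@@H]2[C@H]1C2(C)C | intermediate
6 | 3-bromo-1,1-dimethoxypropane | COC(OC)CCBr | starting material
7 | lithiated lactone (C1-lithio derivative of 5) | O=C1OC[C@@H]2[C@@]1([Li])C2(C)C | intermediate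
8 | (1S,5S)-1-(3,3-dimethoxypropyl)-6,6-dimethyl-3-oxabicyclo[3.1.0]hexan-2-one | O=C1OC[C@@H]2[C@@]1(CCC(OC)OC)C2(C)C | intermediate
9 | sodium (1S,3S)-1-(3,3-dimethoxypropyl)-2,2-dimethyl-3-[(phenylsulfanyl)methyl]cyclopropane-1-carboxylate | [Na+].[O-]C(=O)[C@@]1(CCC(OC)OC)[C@@H](CSc2ccccc2)C1(C)C | intermediate
10 | (1S,3S)-1-(3,3-dimethoxypropyl)-2,2-dimethyl-3-[(phenylsulfanyl)methyl]cyclopropane-1-carboxylic acid | OC(=O)[C@@]1(CCC(OC)OC)[C@@H](CSc2ccccc2)C1(C)C | intermediate
11 | (1S,3S)-1-(3,3-dimethoxypropyl)-2,2-dimethyl-3-[(phenylsulfonyl)methyl]cyclopropane-1-carboxylic acid | OC(=O)[C@@]1(CCC(OC)OC)[C@@H](CS(=O)(=O)c2ccccc2)C1(C)C | intermediate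
12 | [(1S,3S)-1-(3,3-dimethoxypropyl)-2,2-dimethyl-3-[(phenylsulfonyl)methyl]cyclopropyl]methanol | OC[C@@]1(CCC(OC)OC)[C@@H](CS(=O)(=O)c2ccccc2)C1(C)C | intermediate
13 | O-{[(1S,3S)-1-(3,3-dimethoxypropyl)-2,2-dimethyl-3-[(phenylsulfonyl)methyl]cyclopropyl]methyl} O-phenyl carbonothioate | S=C(Oc1ccccc1)OC[C@@]1(CCC(OC)OC)[C@@H](CS(=O)(=O)c2ccccc2)C1(C)C | intermediate
14 | O-{[(1S,3S)-2,2-dimethyl-1-(3-oxopropyl)-3-[(phenylsulfonyl)methyl]cyclopropyl]methyl} O-phenyl carbonothioate | S=C(Oc1ccccc1)OC[C@@]1(CCC=O)[C@@H](CS(=O)(=O)c2ccccc2)C1(C)C | intermediate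
15 | diethylborinate of 16 | O=S(=O)(c1ccccc1)C[C@@H]1C(=C)CC[C@H](OB(CC)CC)C1(C)C | intermediate
16 | (1S,3R)-2,2-dimethyl-4-methylidene-3-[(phenylsulfonyl)methyl]cyclohexan-1-ol | O=S(=O)(c1ccccc1)C[C@@H]1C(=C)CC[C@H](O)C1(C)C | intermediate
17 | (1S,5R)-4,6,6-trimethyl-5-[(phenylsulfonyl)methyl]cyclohex-3-en-1-ol | O=S(=O)(c1ccccc1)C[C@@H]1C(C)=CC[C@H](O)C1(C)C | intermediate
18 | 3-bromo-1-(trimethylsilyl)prop-1-yne | C[Si](C)(C)C#CCBr | starting material
19 | dilithio derivative of 17 (lithium alkoxide, alpha-sulfonyl carbanion) | [Li]C(S(=O)(=O)c1ccccc1)[C@@H]1C(C)=CC[C@H](O[Li])C1(C)C | intermediate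
20 | (1S,5R)-4,6,6-trimethyl-5-[1-(phenylsulfonyl)-4-(trimethylsilyl)but-3-yn-1-yl]cyclohex-3-en-1-ol (epimers at the sulfone carbon) | C[Si](C)(C)C#CCC(S(=O)(=O)c1ccccc1)[C@@H]1C(C)=CC[C@H](O)C1(C)C | intermediate
21 | (1S,5R)-4,6,6-trimethyl-5-[4-(trimethylsilyl)but-3-yn-1-yl]cyclohex-3-en-1-ol | C[Si](C)(C)C#CCC[C@@H]1C(C)=CC[C@H](O)C1(C)C | intermediate
22 | (1S,5R)-5-(but-3-yn-1-yl)-4,6,6-trimethylcyclohex-3-en-1-ol | C#CCC[C@@H]1C(C)=CC[C@H](O)C1(C)C | intermediate
23 | (E)-alkenyl(dimethyl)alane of 22, O-dimethylaluminium alkoxide | C[Al](C)/C=C(\C)CC[C@@H]1C(C)=CC[C@H](O[Al](C)C)C1(C)C | intermediate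
24 | (1S,5R)-5-[(3E)-4-iodo-3-methylbut-3-en-1-yl]-4,6,6-trimethylcyclohex-3-en-1-ol | I/C=C(\C)CC[C@@H]1C(C)=CC[C@H](O)C1(C)C | intermediate
25 | (2E,6E)-farnesol | CC(C)=CCC/C(C)=C/CC/C(C)=C/CO | starting material
26 | (2E,6E)-farnesal | CC(C)=CCC/C(C)=C/CC/C(C)=C/C=O | intermediate
27 | (3E,7E)-4,8,12-trimethyltrideca-1,3,7,11-tetraene | C=C/C=C(\C)CC/C=C(\C)CCC=C(C)C | intermediate
28 | 9-[(3E,7E)-4,8,12-trimethyltrideca-3,7,11-trien-1-yl]-9-borabicyclo[3.3.1]nonane | CC(C)=CCC/C(C)=C/CC/C(C)=C/CCB1C2CCCC1CCC2 | intermediate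
29 | camelliol C, (1S,5R)-4,6,6-trimethyl-5-[(3E,7E,11E)-3,8,12,16-tetramethylheptadeca-3,7,11,15-tetraen-1-yl]cyclohex-3-en-1-ol | CC(C)=CCC/C(C)=C/CC/C(C)=C/CC/C=C(\C)CC[C@@H]1C(C)=CC[C@H](O)C1(C)C | target

**Step count**

Total step count: 17. Longest linear sequence: 15 (steps 1–14 and 17).

**Steps most likely to fail**

Step 10. The ring opening may be poorly regioselective (C10–C5 cleavage, followed by loss of the sulfonyl radical), and hydrogen transfer to the tertiary C4 radical may outrun its addition to the aldehyde. The fallback separates ring opening from ring closure. From alcohol 12, MgI2·OEt2 in Et2O/PhH at 0 °C would bring about the cationic cyclopropylcarbinyl-to-homoallyl rearrangement (Julia olefin synthesis mode), which is strictly Markovnikov, and should give tertiary iodide (3S)-2-iodo-7,7-dimethoxy-2-methyl-4-methylidene-3-[(phenylsulfonyl)methyl]heptane F1. PPTS in wet acetone would then free the aldehyde (5S)-6-iodo-6-methyl-4-methylidene-5-[(phenylsulfonyl)methyl]heptanal F2. Et3B with slow admission of air in PhH at rt (iodine-atom-transfer chain with no hydrogen donor present) would generate the same tertiary radical, which cyclizes onto the aldehyde and is trapped as borinate 15; aqueous work-up returns to the route at 16.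

Step 11. Hydrogen-atom return may also occur from C5–H (giving the tetrasubstituted isomer), or the isomerization may stall. The fallback is a regiospecific two-step transposition from 16. Riley oxidation (SeO2 cat., t-BuOOH, CH2Cl2) at the allylic methylene C1 should give the C1-hydroxy derivative of 16 (allylic alcohol, either epimer) F3. Mitsunobu displacement of this allylic hydroxyl with 2-nitrobenzenesulfonylhydrazide (PPh3, DEAD, THF, −30 °C) should give the allylic N-(2-nitrobenzenesulfonyl)hydrazine F4; the C3 hydroxyl next to the quaternary carbon should not react. On warming, F4 loses sulfinic acid and then N2 by a retro-ene shift of the diazene, which delivers hydrogen to C25 and sets the double bond at C10=C1, coming back to the route at 17.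

Step 4. The hindered bridgehead anion 7 may react too slowly with the unactivated bromide 6, so that proton transfer and elimination take over. The fallback uses a reactive allylic electrophile and adjusts the arm afterwards. From 5, LiN(i-Pr)2 and then allyl bromide should give (1S,5S)-6,6-dimethyl-1-(prop-2-en-1-yl)-3-oxabicyclo[3.1.0]hexan-2-one F5. Hydroboration–oxidation (9-BBN; NaBO3) should give (1S,5S)-1-(3-hydroxypropyl)-6,6-dimethyl-3-oxabicyclo[3.1.0]hexan-2-one F6, and Dess–Martin oxidation 3-[(1S,5S)-6,6-dimethyl-2-oxo-3-oxabicyclo[3.1.0]hexan-1-yl]propanal F7. HC(OMe)3 with PPTS in MeOH would convert F7 into the dimethyl acetal, which is 8.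

**Further compounds**

F1 | step 10 | (3S)-2-iodo-7,7-dimethoxy-2-methyl-4-methylidene-3-[(phenylsulfonyl)methyl]heptane | IC(C)(C)[C@H](CS(=O)(=O)c1ccccc1)C(=C)CCC(OC)OC
F2 | step 10 | (5S)-6-iodo-6-methyl-4-methylidene-5-[(phenylsulfonyl)methyl]heptanal | IC(C)(C)[C@H](CS(=O)(=O)c1ccccc1)C(=C)CCC=O
F3 | step 11 | C1-hydroxy derivative of 16 (allylic alcohol, either epimer) | O=S(=O)(c1ccccc1)C[C@@H]1C(=C)C(O)C[C@H](O)C1(C)C
F4 | step 11 | allylic N-(2-nitrobenzenesulfonyl)hydrazine from F3 | O=S(=O)(c1ccccc1)C[C@@H]1C(=C)C(N(N)S(=O)(=O)c2ccccc2[N+](=O)[O-])C[C@H](O)C1(C)C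
F5 | step 4 | (1S,5S)-6,6-dimethyl-1-(prop-2-en-1-yl)-3-oxabicyclo[3.1.0]hexan-2-one | O=C1OC[C@@H]2[C@@]1(CC=C)C2(C)C
F6 | step 4 | (1S,5S)-1-(3-hydroxypropyl)-6,6-dimethyl-3-oxabicyclo[3.1.0]hexan-2-one | O=C1OC[C@@H]2[C@@]1(CCCO)C2(C)C
F7 | step 4 | 3-[(1S,5S)-6,6-dimethyl-2-oxo-3-oxabicyclo[3.1.0]hexan-1-yl]propanal | O=C1OC[C@@H]2[C@@]1(CCC=O)C2(C)C
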